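**Retrosynthetic overview**
1. The target comes from its N1-TIPS derivative, so fluoride desilylation is the last step.
2. Key disconnection is the N1'–C3 bond. It splits into an indol-3-yl(mesityl)iodonium salt (C3 electrophile) and free N–H 6-prenylindole (N nucleophile), joined by a new copper-catalysed coupling.
3. The iodonium salt comes from N-TIPS-6-prenylindole, which comes from 6-prenylindole. Both halves therefore derive from one monomer.
4. 6-Prenylindole comes from 6-bromoindole and a prenylstannane, forming the C6–CH2 bond by Stille coupling.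
5. Ring order: no ring is built. Both indole bicycles are bought intact as 6-bromoindole.

Assumption: the SMILES has no stereocentre and no E/Z alkene, and the N1'–C3 axis is flanked only by hydrogens and rotates freely. The compound is therefore achiral, and "single enantiomer" is read as the one constitution drawn.

**Step 1**
Reactants: 1 6-bromo-1H-indole; 2 tributyl(3-methylbut-2-en-1-yl)stannane
Product: 3 6-(3-methylbut-2-en-1-yl)-1H-indole (6-prenylindole)
Conditions: Pd(PPh3)4 (5 mol %), DMF, 100 °C, 16 h
Reagents that add atoms: none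
Why: Stille cross-coupling, in which zerovalent palladium inserts into the C6–Br bond, the allylic stannane transmetalates, and reductive elimination from the η3-prenyl complex at its unhindered CH2 terminus gives the linear prenyl arene, while the neutral conditions tolerate the free N–H.

**Step 2**
Reactants: 3 6-(3-methylbut-2-en-1-yl)-1H-indole
Product: 5 6-(3-methylbut-2-en-1-yl)-1-(triisopropylsilyl)-1H-indole, via sodium 6-prenylindol-1-ide 4 (not isolated)
Conditions: NaH (1.2 equiv), THF, 0 °C; then TIPSCl (1.1 equiv), 0 °C to rt
Reagents that add atoms: chlorotriisopropylsilane (TIPSCl), CC(C)[Si](Cl)(C(C)C)C(C)C; NaH, [Na+].[H-] (its sodium stays only in 4)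
Why: Standard N-deprotonation and N-silylation (substitution at silicon) of an indole, where the bulky TIPS group masks N1, shields C2 and leaves C3 as the only reactive site, and the prenyl group is inert to NaH.

**Step 3**
Reactants: 5 6-(3-methylbut-2-en-1-yl)-1-(triisopropylsilyl)-1H-indole
Product: 6 [6-(3-methylbut-2-en-1-yl)-1-(triisopropylsilyl)-1H-indol-3-yl](2,4,6-trimethylphenyl)iodonium 4-methylbenzenesulfonate
Conditions: MesI(OAc)2 (1.05 equiv), TsOH·H2O (1.05 equiv), MeCN, rt, 15 min; then 5, CH2Cl2/MeCN, −20 to 0 °C; precipitation from Et2O/pentane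
Reagents that add atoms: iodomesitylene diacetate, CC(=O)OI(OC(C)=O)c1c(C)cc(C)cc1C; p-toluenesulfonic acid monohydrate, Cc1ccc(S(=O)(=O)O)cc1.O
Why: Electrophilic aromatic substitution by a Koser-type trivalent iodine reagent (the known synthesis of aryl(heteroaryl)iodonium salts) occurs at C3, because C3 is several orders of magnitude more nucleophilic than the trisubstituted prenyl alkene and C2 is blocked by TIPS, and isolating the salt removes all free oxidant before the coupling.

**Step 4**
Reactants: 6 [6-(3-methylbut-2-en-1-yl)-1-(triisopropylsilyl)-1H-indol-3-yl](2,4,6-trimethylphenyl)iodonium 4-methylbenzenesulfonate; 3 6-(3-methylbut-2-en-1-yl)-1H-indole (1.5 equiv)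
Product: 7 6-(3-methylbut-2-en-1-yl)-3-[6-(3-methylbut-2-en-1-yl)-1H-indol-1-yl]-1-(triisopropylsilyl)-1H-indole
Conditions: [Cu(MeCN)4]PF6 (10 mol %), 1,10-phenanthroline (12 mol %), K3PO4 (2.0 equiv), 4 Å MS, 1,4-dioxane, 40 °C, dark
Reagents that add atoms: none
Why: Proposed new method: copper-catalysed N-(indol-3-yl)ation of a free N–H indole by an indol-3-yl(mesityl)iodonium salt, overall a formal C3–H/N–H cross-coupling of two indoles; K3PO4 and the phenanthroline-ligated monovalent copper first convert 3 into a copper N-indolide, the weak hypervalent C–I bond of 6 then adds oxidatively at 40 °C with transfer of the less hindered, more electron-rich indol-3-yl group (mesityl stays on iodine as a dummy ligand), and the neutral trivalent copper (indol-3-yl)(N-indolyl) complex undergoes fast C–N reductive elimination; binding nitrogen to copper before the oxidation steers away from the C3'-arylation typical of cationic aryl-copper species with neutral indoles, TIPS prevents attack at C2 and self-coupling of the electrophile, and the absence of free oxidant leaves the prenyl groups and the free C3'–H of 7 untouched; the closest known reaction types are Ullmann–Goldberg-type N-arylation of azoles with diaryliodonium salts and the copper-catalysed amination or azidation of heteroaryl(aryl)iodonium salts with amines or azide, neither shown for an N–H indole paired with an indolyliodonium salt to make an N1–C3' biindole bond.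

**Step 5**
Reactants: 7 6-(3-methylbut-2-en-1-yl)-3-[6-(3-methylbut-2-en-1-yl)-1H-indol-1-yl]-1-(triisopropylsilyl)-1H-indole
Product: 8 6-(3-methylbut-2-en-1-yl)-3-[6-(3-methylbut-2-en-1-yl)-1H-indol-1-yl]-1H-indole (target)
Conditions: TBAF (1.1 equiv, 1 M in THF), THF, 0 °C, 30 min
Reagents that add atoms: none
Why: Fluoride-induced N–Si cleavage (desilylation), driven by the strong Si–F bond and the good indolide leaving group, proceeds under conditions that do not touch the prenyl alkenes or the N1'–C3 bond, and there is no stereocentre to set or lose.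

**Compound list**
1 | 6-bromo-1H-indole | Brc1ccc2cc[nH]c2c1 | starting material
2 | tributyl(3-methylbut-2-en-1-yl)stannane | CCCC[Sn](CCCC)(CCCC)CC=C(C)C | starting material
3 | 6-(3-methylbut-2-en-1-yl)-1H-indole | CC(C)=CCc1ccc2cc[nH]c2c1 | intermediate
4 | sodium 6-(3-methylbut-2-en-1-yl)indol-1-ide | CC(C)=CCc1ccc2cc[n-]c2c1.[Na+] | intermediate (not isolated)
5 | 6-(3-methylbut-2-en-1-yl)-1-(triisopropylsilyl)-1H-indole | CC(C)=CCc1ccc2ccn([Si](C(C)C)(C(C)C)C(C)C)c2c1 | intermediate
6 | [6-(3-methylbut-2-en-1-yl)-1-(triisopropylsilyl)-1H-indol-3-yl](2,4,6-trimethylphenyl)iodonium 4-methylbenzenesulfonate | CC(C)=CCc1ccc2c([I+]c3c(C)cc(C)cc3C)cn([Si](C(C)C)(C(C)C)C(C)C)c2c1.Cc1ccc(S(=O)(=O)[O-])cc1 | intermediate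
7 | 6-(3-methylbut-2-en-1-yl)-3-[6-(3-methylbut-2-en-1-yl)-1H-indol-1-yl]-1-(triisopropylsilyl)-1H-indole | CC(C)=CCc1ccc2c(-n3ccc4ccc(CC=C(C)C)cc43)cn([Si](C(C)C)(C(C)C)C(C)C)c2c1 | intermediate
8 | 6-(3-methylbut-2-en-1-yl)-3-[6-(3-methylbut-2-en-1-yl)-1H-indol-1-yl]-1H-indole | CC(C)=CCc1ccc2c(-n3ccc4ccc(CC=C(C)C)cc43)c[nH]c2c1 | target

**Total step count:** 5. **Longest linear sequence:** 5 steps (1 to 3 to 5 to 6 to 7 to 8). Compound 3 enters twice, as precursor of 5 and as the nucleophile in step 4.

**Three steps most likely to fail**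

1) Step 4, the proposed new coupling.
- Risks: C3'-arylation of 3 giving a 3,3'-biindole, mesityl transfer, collapse of 6 to a 3-iodo- or 3-H-indole, or silyl migration to the nucleophile.
- Fallback (known chemistry): it sets out from 5 and comes back at 7. Compound 5 is brominated at C3 with NBS in THF at −78 °C to give 3-bromo-6-(3-methylbut-2-en-1-yl)-1-(triisopropylsilyl)-1H-indole F1. This heteroaryl bromide is then joined to 3 by a classical Ullmann–Goldberg N-arylation of an indole (CuI, trans-N,N'-dimethylcyclohexane-1,2-diamine, K3PO4, toluene, 110 °C), giving 7.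

2) Step 3, formation of the iodonium salt.
- Risks: attack of the trivalent iodine reagent on the prenyl alkene, electron-transfer dimerisation of the indole, or acid-induced loss of TIPS.
- Fallback: it sets out from 5 and comes back at 7, and it reverses the polarity at C3 so that no hypervalent iodine is needed. Compound 5 undergoes C3-selective C–H borylation ([Ir(OMe)(cod)]2, 4,4'-di-tert-butyl-2,2'-bipyridine, B2pin2, THF, 60 °C). This gives 6-(3-methylbut-2-en-1-yl)-3-(4,4,5,5-tetramethyl-1,3,2-dioxaborolan-2-yl)-1-(triisopropylsilyl)-1H-indole F2. F2 is coupled with 3 in an aerobic Chan–Lam N-arylation (catalytic Cu(OAc)2, pyridine, O2, 4 Å MS, MeCN, 60 °C) to give 7.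

3) Step 1, the Stille prenylation.
- Risks: some branched (reverse-prenyl) isomer, migration of the alkene into conjugation at 100 °C, or slow oxidative addition of the electron-rich bromide.
- Fallback: it sets out from 1 and comes back at 5, and it replaces cross-coupling by organolithium alkylation.
  - Compound 1 is deprotonated with NaH in THF to sodium 6-bromoindol-1-ide F3 and silylated with TIPSCl to give 6-bromo-1-(triisopropylsilyl)-1H-indole F4.
  - Bromine–lithium exchange with t-BuLi (2 equiv, THF, −78 °C) gives 6-lithio-1-(triisopropylsilyl)-1H-indole F5.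
  - F5 is alkylated at the primary carbon of 1-bromo-3-methylbut-2-ene (CC(C)=CCBr) to give 5.
  - Part of this 5 is desilylated with TBAF in THF to supply the 3 needed in step 4.

**Further compounds**
F1 | step 4 | 3-bromo-6-(3-methylbut-2-en-1-yl)-1-(triisopropylsilyl)-1H-indole | CC(C)=CCc1ccc2c(Br)cn([Si](C(C)C)(C(C)C)C(C)C)c2c1
F2 | step 3 | 6-(3-methylbut-2-en-1-yl)-3-(4,4,5,5-tetramethyl-1,3,2-dioxaborolan-2-yl)-1-(triisopropylsilyl)-1H-indole | CC(C)=CCc1ccc2c(B3OC(C)(C)C(C)(C)O3)cn([Si](C(C)C)(C(C)C)C(C)C)c2c1
F3 | step 1 | sodium 6-bromoindol-1-ide | Brc1ccc2cc[n-]c2c1.[Na+]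
F4 | step 1 | 6-bromo-1-(triisopropylsilyl)-1H-indole | Brc1ccc2ccn([Si](C(C)C)(C(C)C)C(C)C)c2c1
F5 | step 1 | 6-lithio-1-(triisopropylsilyl)-1H-indole | [Li]c1ccc2ccn([Si](C(C)C)(C(C)C)C(C)C)c2c1
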